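**Retrosynthetic overview**
- Last step: the 13(S)-vinyl carbinol is released from a 13,14-epoxy-15-ol (iodination, then zinc), so C13 comes from a Sharpless epoxidation.
- Key step: both rings form in one operation from an acyclic C20 epoxy tetraene ester by a cobalt-hydride (MHAT) radical bicyclisation. C4–C5 closes ring A first, C9–C10 then closes ring B, and hydrogen-atom loss gives the 7-ene. The C2 senecioate stereocentre alone steers C5, C9 and C10.
- The acyclic precursor is cut at C5–C6 (B-alkyl Suzuki) into a vinyl iodide ester and a diene epoxy alcohol.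
- The vinyl iodide ester comes from (R)-epichlorohydrin (isopropenyl Grignard, acetylide, Negishi carboalumination–iodination, Steglich ester); the diene epoxy alcohol comes from geranyl acetate (SeO2, Wittig, Sharpless epoxidation).

Assumption: geranyl acetate is the pure (E)-isomer and (R)-epichlorohydrin is at least 99% ee; labdane numbering (C1–C20) is used for positions in the chain and the decalin.

**Route**

Step 1
Reactants: 1 (R)-epichlorohydrin
Product: 2 (2R)-1-chloro-4-methylpent-4-en-2-ol
Conditions: isopropenylmagnesium bromide (1.2 equiv), CuI (10 mol %), THF, −40 → −20 °C; then H2O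
Reagents that add atoms: isopropenylmagnesium bromide CC(=C)[Mg]Br
Why: CuI-catalysed Grignard opening of the epoxide at its unsubstituted carbon (SN2) is faster than chloride displacement, so the chlorohydrin forms with the stereocentre of 1 untouched.

Step 2
Reactants: 2 (2R)-1-chloro-4-methylpent-4-en-2-ol
Product: 4 (4R)-6-methylhept-6-en-1-yn-4-ol, via epoxide 3 (not isolated)
Conditions: lithium acetylide–ethylenediamine complex (LiC≡CH·H2NCH2CH2NH2, 3 equiv), DMSO, 0 °C → rt; then H2O
Reagents that add atoms: lithium acetylide–ethylenediamine complex [Li+].[C-]#C.NCCN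
Why: One equivalent of acetylide closes the chlorohydrin to the terminal epoxide (Williamson closure) and a second opens it at the CH2 terminus (SN2 epoxide alkynylation), never touching the carbinol centre.

Step 3
Reactants: 4 (4R)-6-methylhept-6-en-1-yn-4-ol
Product: 6 (1E,4R)-1-iodo-2,6-dimethylhepta-1,6-dien-4-ol, via alkenylalane 5 (not isolated)
Conditions: Me3Al (3 equiv), Cp2ZrCl2 (0.25 equiv), CH2Cl2, 0 °C → rt; then I2 (1.2 equiv), THF, −30 → 0 °C; aq. K2CO3 work-up
Reagents that add atoms: trimethylaluminium C[Al](C)C; iodine II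
Why: Negishi Cp2ZrCl2-catalysed carboalumination adds Me and Al syn across the terminal alkyne with Me on the internal carbon (the 1,1-disubstituted alkene is inert), and iodinolysis of the C–Al bond with retention gives the (E)-vinyl iodide.

Step 4
Reactants: 6 (1E,4R)-1-iodo-2,6-dimethylhepta-1,6-dien-4-ol; 7 3-methylbut-2-enoic acid (senecioic acid)
Product: 8 (1E,4R)-1-iodo-2,6-dimethylhepta-1,6-dien-4-yl 3-methylbut-2-enoate
Conditions: 7 (1.3 equiv), DCC (1.4 equiv), DMAP (10 mol %), CH2Cl2, 0 °C → rt
Reagents that add atoms: none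
Why: Steglich esterification acylates the secondary alcohol with retention at carbon; low temperature and only catalytic DMAP limit deconjugation of the senecioyl group.

Step 5
Reactants: 9 geranyl acetate
Product: 10 (2E,6E)-3,7-dimethyl-8-oxoocta-2,6-dien-1-yl acetate
Conditions: SeO2 (1.1 equiv), 95% EtOH, reflux
Reagents that add atoms: selenium dioxide O=[Se]=O
Why: SeO2 allylic oxidation (ene reaction, then [2,3]-shift) attacks the electron-richer distal trisubstituted alkene at its (E)-methyl group and carries it on to the (E)-enal; a moderate yield is expected.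

Step 6
Reactants: 10 (2E,6E)-3,7-dimethyl-8-oxoocta-2,6-dien-1-yl acetate
Product: 12 (2E,6E)-3,7-dimethylnona-2,6,8-trien-1-ol, via diene acetate 11 (not isolated)
Conditions: methyltriphenylphosphonium bromide (1.3 equiv), KOtBu (1.25 equiv), THF, 0 °C, then 10, −78 → 0 °C; then MeOH, K2CO3 (20 mol %), rt
Reagents that add atoms: methyltriphenylphosphonium bromide C[P+](c1ccccc1)(c1ccccc1)c1ccccc1.[Br-]
Why: Wittig methylenation turns the enal into the conjugated diene without changing alkene geometry, and base-catalysed methanolysis in the same flask removes the acetate.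

Step 7
Reactants: 12 (2E,6E)-3,7-dimethylnona-2,6,8-trien-1-ol
Product: 13 [(2S,3S)-3-methyl-3-[(3E)-4-methylhexa-3,5-dien-1-yl]oxiran-2-yl]methanol
Conditions: Ti(OiPr)4 (10 mol %), L-(+)-diethyl tartrate (12 mol %), t-BuOOH (2 equiv, decane solution), 4 Å molecular sieves, CH2Cl2, −20 °C
Reagents that add atoms: tert-butyl hydroperoxide CC(C)(C)OO
Why: Katsuki–Sharpless asymmetric epoxidation touches only the allylic-alcohol alkene, and the L-(+)-tartrate catalyst gives the (2S,3S)-epoxy alcohol (as with geraniol), which fixes the later C13 and the temporary C14 configuration.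

Step 8
Reactants: 13 [(2S,3S)-3-methyl-3-[(3E)-4-methylhexa-3,5-dien-1-yl]oxiran-2-yl]methanol; 8 (1E,4R)-1-iodo-2,6-dimethylhepta-1,6-dien-4-yl 3-methylbut-2-enoate
Product: 15 (4R,6E,10E)-13-[(2S,3S)-3-(hydroxymethyl)-2-methyloxiran-2-yl]-2,6,10-trimethyltrideca-1,6,10-trien-4-yl 3-methylbut-2-enoate, via alkylborane 14 (not isolated)
Conditions: 13 (1.25 equiv), 9-BBN (2.2 equiv B–H per 13), THF, 0 °C → rt; then 3 M aq. Cs2CO3 (quenches residual B–H); then 8 (1.0 equiv), Pd(dppf)Cl2 (5 mol %), AsPh3 (10 mol %), DMF, rt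
Reagents that add atoms: none
Why: 9-BBN hydroborates only the terminal CH2 of the diene (anti-Markovnikov; the trisubstituted alkene and the epoxide are inert), and B-alkyl Suzuki–Miyaura coupling with the vinyl iodide forms C5–C6 with retention of the (E)-geometry.

Step 9
Reactants: 15 (4R,6E,10E)-13-[(2S,3S)-3-(hydroxymethyl)-2-methyloxiran-2-yl]-2,6,10-trimethyltrideca-1,6,10-trien-4-yl 3-methylbut-2-enoate
Product: 17 (2R,5R,9R,10R,13S,14S)-13,14-epoxy-15-hydroxylabd-7-en-2-yl 3-methylbut-2-enoate, via exocyclic alkene 16 (not isolated)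
Conditions: chloro[N,N'-bis(3,5-di-tert-butylsalicylidene)-1,2-cyclohexanediaminato]cobalt, (salen)CoCl (3 mol %), PhSiH3 (6 mol %), benzene (0.01 M), 22 °C, argon
Reagents that add atoms: none
Why: Proposed new method: the cobalt hydride formed from the trivalent cobalt complex (salen)CoCl and PhSiH3 transfers a hydrogen atom (MHAT) only to the 1,1-disubstituted alkene of 15; the C4 tertiary radical closes ring A by 6-endo attack on C5 of the (E)-C5=C10 alkene and the C10 radical closes ring B by 6-endo attack on C9 of the (E)-C8=C9 alkene through a chair–chair array with the C2 ester equatorial (an axial C2–O would clash with a C4 methyl and the C10 methyl), so the C2 centre sets C5, C10 and C9 (trans ring fusion, C11 equatorial, ester trans to C20); divalent (salen)Co then removes a hydrogen atom next to the C8 radical, and because the exocyclic alkene 16 is again a 1,1-disubstituted MHAT acceptor while the trisubstituted 7-ene is not, the material should converge on 17; the closest known reaction types are (salen)CoCl-catalysed MHAT cycloisomerisation and alkene isomerisation, MHAT-initiated radical–polar crossover polyene bicyclisation from the same isopropenyl initiator, and Cp2TiCl-mediated radical epoxypolyene bicyclisation.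

Step 10
Reactants: 17 (2R,5R,9R,10R,13S,14S)-13,14-epoxy-15-hydroxylabd-7-en-2-yl 3-methylbut-2-enoate
Product: 19 (2R,5R,9R,10R,13S)-13-hydroxylabda-7,14-dien-2-yl 3-methylbut-2-enoate (target), via epoxy iodide 18 (not isolated)
Conditions: PPh3 (1.5 equiv), I2 (1.4 equiv), imidazole (3 equiv), THF, 0 °C; then Zn dust (10 equiv), AcOH (5 equiv), EtOH, rt
Reagents that add atoms: none
Why: Garegg-type iodination of the primary alcohol followed by zinc-mediated reductive β-elimination opens the epoxide to the tertiary allylic alcohol with the C13–O bond, and so the C13 configuration from step 7, intact.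

**Compound list**

1 | (R)-epichlorohydrin, (2R)-2-(chloromethyl)oxirane | ClC[C@H]1CO1 | starting material
2 | (2R)-1-chloro-4-methylpent-4-en-2-ol | C=C(C)C[C@@H](O)CCl | intermediate
3 | (2R)-2-(2-methylprop-2-en-1-yl)oxirane (not isolated) | C=C(C)C[C@@H]1CO1 | intermediate
4 | (4R)-6-methylhept-6-en-1-yn-4-ol | C=C(C)C[C@@H](O)CC#C | intermediate
5 | (1E,4R)-1-(dimethylalumanyl)-2,6-dimethylhepta-1,6-dien-4-ol as its O-dimethylaluminium alkoxide (not isolated) | C=C(C)C[C@@H](O[Al](C)C)C/C(C)=C/[Al](C)C | intermediate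
6 | (1E,4R)-1-iodo-2,6-dimethylhepta-1,6-dien-4-ol | C=C(C)C[C@@H](O)C/C(C)=C/I | intermediate
7 | 3-methylbut-2-enoic acid (senecioic acid) | CC(C)=CC(=O)O | starting material
8 | (1E,4R)-1-iodo-2,6-dimethylhepta-1,6-dien-4-yl 3-methylbut-2-enoate | C=C(C)C[C@@H](OC(=O)C=C(C)C)C/C(C)=C/I | intermediate
9 | geranyl acetate, (2E)-3,7-dimethylocta-2,6-dien-1-yl acetate | CC(C)=CCC/C(C)=C/COC(C)=O | starting material
10 | (2E,6E)-3,7-dimethyl-8-oxoocta-2,6-dien-1-yl acetate | O=C/C(C)=C/CC/C(C)=C/COC(C)=O | intermediate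
11 | (2E,6E)-3,7-dimethylnona-2,6,8-trien-1-yl acetate (not isolated) | C=C/C(C)=C/CC/C(C)=C/COC(C)=O | intermediate
12 | (2E,6E)-3,7-dimethylnona-2,6,8-trien-1-ol | C=C/C(C)=C/CC/C(C)=C/CO | intermediate
13 | [(2S,3S)-3-methyl-3-[(3E)-4-methylhexa-3,5-dien-1-yl]oxiran-2-yl]methanol | C=C/C(C)=C/CC[C@]1(C)O[C@H]1CO | intermediate
14 | 9-BBN adduct of 13: 9-borabicyclo[3.3.1]nonan-9-yl on the former terminal diene carbon (C6) and a second 9-BBN unit as O-borinate on the hydroxyl (not isolated) | B1(C2CCCC1CCC2)CC/C(C)=C/CC[C@]3(C)O[C@H]3COB4C5CCCC4CCC5 | intermediate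
15 | (4R,6E,10E)-13-[(2S,3S)-3-(hydroxymethyl)-2-methyloxiran-2-yl]-2,6,10-trimethyltrideca-1,6,10-trien-4-yl 3-methylbut-2-enoate | C=C(C)C[C@@H](OC(=O)C=C(C)C)C/C(C)=C/CC/C(C)=C/CC[C@]1(C)O[C@H]1CO | intermediate
16 | (2R,5R,9R,10R,13S,14S)-13,14-epoxy-15-hydroxylabd-8(17)-en-2-yl 3-methylbut-2-enoate, the exocyclic alkene isomer of 17 (not isolated) | OC[C@@H]3O[C@@]3(C)CC[C@@H]1C(=C)CC[C@@H]2C(C)(C)C[C@@H](OC(=O)C=C(C)C)C[C@@]12C | intermediate
17 | (2R,5R,9R,10R,13S,14S)-13,14-epoxy-15-hydroxylabd-7-en-2-yl 3-methylbut-2-enoate; ent-labdane trans-decalin, 2-ester equatorial and trans to the C10 methyl, side chain at C9 cis to the C10 methyl | OC[C@@H]3O[C@@]3(C)CC[C@@H]1C(C)=CC[C@@H]2C(C)(C)C[C@@H](OC(=O)C=C(C)C)C[C@@]12C | intermediate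
18 | (2R,5R,9R,10R,13S,14R)-13,14-epoxy-15-iodolabd-7-en-2-yl 3-methylbut-2-enoate (same geometry as 17; not isolated) | IC[C@@H]3O[C@@]3(C)CC[C@@H]1C(C)=CC[C@@H]2C(C)(C)C[C@@H](OC(=O)C=C(C)C)C[C@@]12C | intermediate
19 | (2R,4aR,8R,8aR)-8-[(3S)-3-hydroxy-3-methylpent-4-en-1-yl]-4,4,7,8a-tetramethyl-1,2,3,4,4a,5,8,8a-octahydronaphthalen-2-yl 3-methylbut-2-enoate, i.e. (2R,5R,9R,10R,13S)-13-hydroxylabda-7,14-dien-2-yl 3-methylbut-2-enoate | C=C[C@@](C)(O)CC[C@@H]1C(C)=CC[C@@H]2C(C)(C)C[C@@H](OC(=O)C=C(C)C)C[C@@]12C | target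

**Step count and risk**

Total steps: 10. Longest linear sequence: 7 (steps 1, 2, 3, 4, 8, 9, 10).

The three steps most likely to fail are 9, 8 and 10.

Step 9 (radical bicyclisation). The main risks are hydrogen-atom return before ring closure (isomerising the isopropenyl group to an unreactive trisubstituted alkene) and modest control from C2. The fallback sets out from diene acetate 11 (taken from step 6 by leaving out the methanolysis) and vinyl iodide 8, and comes back at 17. Hydroboration of 11 with 9-BBN gives the alkylborane F1, which is coupled with 8 under the step 8 conditions to give the tetraene acetate F2. F2 is cyclised under oxidative MHAT radical–polar crossover conditions ((salen)CoCl 5 mol %, N-fluoro-2,4,6-trimethylpyridinium triflate, (Me2SiH)2O, HFIP, 0 °C). Here the cascade is closed irreversibly by oxidation to the C8 cation and proton loss, and the electron-poor allylic acetate alkene does not act as a third ring-closing partner; this gives the bicyclic acetate F3. Selective methanolysis of the primary acetate (K2CO3, MeOH, 0 °C) gives the bicyclic allylic alcohol F4. Sharpless epoxidation of F4 (Ti(OiPr)4, L-(+)-diethyl tartrate, t-BuOOH) then gives 17.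

Step 8 (hydroboration and Suzuki coupling with a free epoxy alcohol). The risk is Payne rearrangement or opening of the epoxy alcohol by boron or base. The fallback sets out from dienol 12 and vinyl iodide 8, and comes back at 15. Hydroboration of 12 with 9-BBN (2.2 equiv) gives the bis-boron adduct F5, and Suzuki coupling with 8 gives the tetraenol F6. Sharpless epoxidation of F6 (Ti(OiPr)4, L-(+)-diethyl tartrate, t-BuOOH), which touches only the allylic-alcohol alkene, gives 15. The epoxidation is moved after the coupling and step 7 is dropped, so the step count is unchanged.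

Step 10 (iodination and zinc elimination on the finished skeleton). The risk is iodide opening of the epoxide or incomplete elimination. The fallback sets out from 17 and comes back at 19. Dess–Martin oxidation (NaHCO3, CH2Cl2) gives the epoxy aldehyde F7. Hydrazine hydrate with catalytic AcOH in MeOH at 0 °C forms the hydrazone F8, which undergoes Wharton transposition with loss of nitrogen to give 19.

**Further compounds**

F1 | step 9 | (2E,6E)-9-(9-borabicyclo[3.3.1]nonan-9-yl)-3,7-dimethylnona-2,6-dien-1-yl acetate | B1(C2CCCC1CCC2)CC/C(C)=C/CC/C(C)=C/COC(C)=O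
F2 | step 9 | (2E,6E,10E,13R)-3,7,11,15-tetramethyl-13-[(3-methylbut-2-enoyl)oxy]hexadeca-2,6,10,15-tetraen-1-yl acetate | C=C(C)C[C@@H](OC(=O)C=C(C)C)C/C(C)=C/CC/C(C)=C/CC/C(C)=C/COC(C)=O
F3 | step 9 | (2R,5R,9R,10R,13E)-15-acetoxylabda-7,13-dien-2-yl 3-methylbut-2-enoate | CC(=O)OC/C=C(\C)CC[C@@H]1C(C)=CC[C@@H]2C(C)(C)C[C@@H](OC(=O)C=C(C)C)C[C@@]12C
F4 | step 9 | (2R,5R,9R,10R,13E)-15-hydroxylabda-7,13-dien-2-yl 3-methylbut-2-enoate | OC/C=C(\C)CC[C@@H]1C(C)=CC[C@@H]2C(C)(C)C[C@@H](OC(=O)C=C(C)C)C[C@@]12C
F5 | step 8 | 9-BBN adduct of 12: 9-borabicyclo[3.3.1]nonan-9-yl on C9 of the (2E,6E)-3,7-dimethylnona-2,6-dienyl chain and a second 9-BBN unit as O-borinate | B1(C2CCCC1CCC2)CC/C(C)=C/CC/C(C)=C/COB3C4CCCC3CCC4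
F6 | step 8 | (2E,6E,10E,13R)-1-hydroxy-3,7,11,15-tetramethylhexadeca-2,6,10,15-tetraen-13-yl 3-methylbut-2-enoate | C=C(C)C[C@@H](OC(=O)C=C(C)C)C/C(C)=C/CC/C(C)=C/CC/C(C)=C/CO
F7 | step 10 | (2R,5R,9R,10R,13S,14R)-13,14-epoxy-15-oxolabd-7-en-2-yl 3-methylbut-2-enoate | O=C[C@@H]3O[C@@]3(C)CC[C@@H]1C(C)=CC[C@@H]2C(C)(C)C[C@@H](OC(=O)C=C(C)C)C[C@@]12C
F8 | step 10 | hydrazone of F7 at C15 | NN=C[C@@H]3O[C@@]3(C)CC[C@@H]1C(C)=CC[C@@H]2C(C)(C)C[C@@H](OC(=O)C=C(C)C)C[C@@]12C
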